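**Plan**
- Ring numbering of the target: C1 (C=O), C2 (OH), C3 (CH3), C4 (C=O), C5 (OH), C6 (chain). The retrosynthesis first removes the oxygens on C1 and C5, the two carbons flanking C6, which leads to a 2-methyl-5-alkylresorcinol. It then opens the benzene ring at the bond from the chain-bearing carbon to its carboxyl-bearing neighbour (aldol), giving a linear 4-methyl-3,5,7-triketo ester.
- Enabling feature: in the six-membered carbocycle the methyl-bearing C3 lies between the oxygenated C2 and C4 and para to the chain-bearing C6. This is the pattern of a tetraketide (fatty acyl starter plus three C2 units, one methylated) folded by an aldol from chain C2 to chain C7.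
- The open chain is cut at C6–C7 (acylation of a diketo ester trianion by a C20 Weinreb amide), at C1–C2 (carbonate acylation of a diketone dianion) and at the side-chain C14'=C15' double bond (Julia–Kocienski olefination).
- Forward: olefination first, then union of the two chain fragments, then the single ring by aldol aromatisation, decarboxylation, and two ring oxygenations (radical oxidation to the hydroxyquinone, then amine addition, reoxidation and hydrolysis).
- Stereochemistry: there is no stereocentre; the E double bond comes from the Julia–Kocienski step and is not touched afterwards.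

Key step: step 8

Remark: the polycarbonyl compounds 13, 15 and 16 (and F1, F3, F6) are mixtures of keto–enol tautomers (16 also of diastereomers) and are drawn and named in their keto forms; the target is drawn as its 2,5-dihydroxy-1,4-quinone tautomer.

**Step 1**
Reactants: 1 1-bromopentane; 2 1-phenyl-1H-tetrazole-5-thiol
Product: 3 5-(pentylsulfanyl)-1-phenyl-1H-tetrazole
Conditions: K2CO3, acetone, reflux
Reagents that add atoms: none
Why: The thiolate displaces bromide from the unhindered primary bromide in an SN2 S-alkylation.

**Step 2**
Reactants: 3 5-(pentylsulfanyl)-1-phenyl-1H-tetrazole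
Product: 4 5-(pentylsulfonyl)-1-phenyl-1H-tetrazole
Conditions: 30% aq. H2O2, (NH4)6Mo7O24·4H2O (cat.), EtOH, 0 °C → rt
Reagents that add atoms: hydrogen peroxide, OO
Why: Molybdate-catalysed peroxide oxidation takes the sulfide through the sulfoxide to the sulfone, the standard entry to Julia–Kocienski reagents.

**Step 3**
Reactants: 5 ω-pentadecalactone (oxacyclohexadecan-2-one)
Product: 6 15-hydroxy-N-methoxy-N-methylpentadecanamide
Conditions: MeNH(OMe)·HCl, iPrMgCl, THF, −20 → 0 °C; aq. NH4Cl
Reagents that add atoms: N,O-dimethylhydroxylamine hydrochloride, CNOC.Cl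
Why: The chloromagnesium amide formed from the amine salt and iPrMgCl opens the unstrained lactone by acyl substitution, and the resulting N-methoxy-N-methylamide is held as a magnesium chelate and does not react further (Weinreb aminolysis of a lactone).

**Step 4**
Reactants: 6 15-hydroxy-N-methoxy-N-methylpentadecanamide
Product: 7 N-methoxy-N-methyl-15-oxopentadecanamide
Conditions: TEMPO (cat.), PhI(OAc)2, CH2Cl2, rt
Reagents that add atoms: none
Why: Oxoammonium-mediated oxidation of the primary alcohol with PhI(OAc)2 as terminal oxidant should stop at the aldehyde in the absence of water and leave the amide untouched.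

**Step 5**
Reactants: 4 5-(pentylsulfonyl)-1-phenyl-1H-tetrazole; 7 N-methoxy-N-methyl-15-oxopentadecanamide
Product: 9 (E)-N-methoxy-N-methylicos-15-enamide, via potassiated sulfone 8 (not isolated)
Conditions: KN(SiMe3)2, DME, −60 °C; then 7, −60 °C → rt
Reagents that add atoms: none
Why: In this Julia–Kocienski olefination the potassium sulfonyl carbanion adds to the aldehyde (far more electrophilic than the amide) through an open transition state to the anti adduct, and Smiles rearrangement followed by antiperiplanar loss of SO2 and tetrazolate should deliver the E alkene.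

**Step 6**
Reactants: 10 3-methylpentane-2,4-dione; 11 dimethyl carbonate
Product: 13 methyl 4-methyl-3,5-dioxohexanoate, via dilithium diketone dianion 12 (not isolated)
Conditions: LiN(iPr)2 (2 equiv), THF, 0 °C; then 11 (0.5 equiv), −78 → 0 °C; cold aq. HCl
Reagents that add atoms: none
Why: Double deprotonation gives the 1,3-dianion, whose terminal carbanion is the more nucleophilic site and is C-acylated by the carbonate (acylation of a β-diketone dianion), the diketone being used in twofold excess because the product is deprotonated by a second equivalent of the dianion.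

**Step 7**
Reactants: 13 methyl 4-methyl-3,5-dioxohexanoate; 9 (E)-N-methoxy-N-methylicos-15-enamide
Product: 15 methyl (E)-4-methyl-3,5,7-trioxohexacos-21-enoate, via trilithium diketo ester trianion 14 (not isolated)
Conditions: LiN(iPr)2 (3 equiv), THF, −78 → 0 °C; then 9 (0.5 equiv), 0 °C; cold aq. HCl; crude 15 used at once
Reagents that add atoms: none
Why: After C4 and C2 are deprotonated the third deprotonation can only occur at the C6 methyl, and this most basic carbanion attacks the Weinreb amide to give a chelated tetrahedral adduct that collapses to the C7 ketone only on acidic work-up (terminal acylation of a β-polycarbonyl polyanion).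

**Step 8**
Reactants: 15 methyl (E)-4-methyl-3,5,7-trioxohexacos-21-enoate
Product: 17 methyl 2,4-dihydroxy-3-methyl-6-[(E)-nonadec-14-enyl]benzoate, via cyclic aldol adduct 16 (not isolated)
Conditions: Cs2CO3, MeOH/THF, 0 °C → rt; then HCl in MeOH, rt
Reagents that add atoms: none
Why: Carbonate in methanol equilibrates the enolates of 15, and the ester-stabilised C2 carbanion adds to the terminal C7 ketone to close the carbocycle C2–C3–C4–C5–C6–C7 in a 6-(enolendo)-exo-trig aldol, giving 16. Acid then eliminates the tertiary hydroxyl and the C3 and C5 ketones enolise, so that aromatisation makes the closure irreversible. The closest known reaction type is the biomimetic aldol cyclo-aromatisation of 3,5,7-triketo esters to β-resorcylates, the laboratory counterpart of the alkylresorcinol synthase cyclisation. No stereocentre has to be controlled, since the three sp3 centres of 16 all become sp2 carbons of the arene. The step needs the C2-to-C7 aldol to prevail over C6-to-C1 Claisen closure, O-cyclisation to a pyranone and a C8-to-C3 aldol: in a protic medium with a mild base the methyl ester (in degenerate exchange with methanol) is a poorer electrophile than the ketone, C8 is not doubly activated, and only the C2-to-C7 adduct can drain to an aromatic ring. Because C4 keeps one hydrogen beside its methyl group, both flanking carbonyls can enolise and the methyl ends between the two phenols, para to the chain.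

**Step 9**
Reactants: 17 methyl 2,4-dihydroxy-3-methyl-6-[(E)-nonadec-14-enyl]benzoate
Product: 19 2-methyl-5-[(E)-nonadec-14-enyl]benzene-1,3-diol, via resorcylic acid 18 (not isolated)
Conditions: KOH, MeOH/H2O, reflux, argon; then aq. HCl to pH 2, 70 °C
Reagents that add atoms: none
Why: Hydroxide cleaves the hindered ester and, after acidification, the β-resorcylic acid loses CO2 by ipso-protonation of the electron-rich ring, as is usual for 2,4-dihydroxybenzoic acids (saponification then protodecarboxylation).

**Step 10**
Reactants: 19 2-methyl-5-[(E)-nonadec-14-enyl]benzene-1,3-diol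
Product: 20 3-hydroxy-2-methyl-5-[(E)-nonadec-14-enyl]cyclohexa-2,5-diene-1,4-dione
Conditions: (KSO3)2NO, aq. KH2PO4, Bu4NHSO4 (cat.), CH2Cl2/H2O, rt
Reagents that add atoms: potassium nitrosodisulfonate (Fremy's salt, (KSO3)2NO), [K+].[K+].[O]N(S(=O)(=O)[O-])S(=O)(=O)[O-]
Why: In this Teuber oxidation the phenoxyl radical is trapped by a second nitrosodisulfonate radical at the free position para to one hydroxyl (the two such positions of 19 are equivalent), and loss of imidodisulfonate gives the p-quinone with the other hydroxyl kept as a vinylogous acid, while the isolated alkene is inert to this oxidant.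

**Step 11**
Reactants: 20 3-hydroxy-2-methyl-5-[(E)-nonadec-14-enyl]cyclohexa-2,5-diene-1,4-dione
Product: 22 2-(benzylamino)-5-hydroxy-6-methyl-3-[(E)-nonadec-14-enyl]cyclohexa-2,5-diene-1,4-dione, via aminohydroquinone 21 (not isolated)
Conditions: BnNH2, EtOH/THF, air, rt
Reagents that add atoms: benzylamine, NCc1ccccc1
Why: The amine adds to the only unsubstituted ring carbon, which is β to the C4 carbonyl (the one not tied up in the vinylogous acid and so the more electrophilic), and air reoxidises the aminohydroquinone, an oxidative amination known for 3-hydroxy-2,5-dialkyl-1,4-benzoquinones with primary amines.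

**Step 12**
Reactants: 22 2-(benzylamino)-5-hydroxy-6-methyl-3-[(E)-nonadec-14-enyl]cyclohexa-2,5-diene-1,4-dione
Product: 23 2,5-dihydroxy-3-methyl-6-[(E)-nonadec-14-enyl]cyclohexa-2,5-diene-1,4-dione
Conditions: 2 M aq. H2SO4, 1,4-dioxane, 80 °C
Reagents that add atoms: water, O
Why: Acid-promoted addition–elimination at the nitrogen-bearing carbon of the vinylogous amide replaces the amine by water (hydrolysis of an aminoquinone to a hydroxyquinone) under conditions too dilute to hydrate the isolated alkene.

**Compound list**
1 | 1-bromopentane | CCCCCBr | starting material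
2 | 1-phenyl-1H-tetrazole-5-thiol | Sc1nnnn1-c1ccccc1 | starting material
3 | 5-(pentylsulfanyl)-1-phenyl-1H-tetrazole | CCCCCSc1nnnn1-c1ccccc1 | intermediate
4 | 5-(pentylsulfonyl)-1-phenyl-1H-tetrazole | CCCCCS(=O)(=O)c1nnnn1-c1ccccc1 | intermediate
5 | ω-pentadecalactone (oxacyclohexadecan-2-one) | O=C1CCCCCCCCCCCCCCO1 | starting material
6 | 15-hydroxy-N-methoxy-N-methylpentadecanamide | CON(C)C(=O)CCCCCCCCCCCCCCO | intermediate
7 | N-methoxy-N-methyl-15-oxopentadecanamide | CON(C)C(=O)CCCCCCCCCCCCCC=O | intermediate
8 | potassium 1-[(1-phenyl-1H-tetrazol-5-yl)sulfonyl]pentan-1-ide (not isolated) | CCCC[CH-]S(=O)(=O)c1nnnn1-c1ccccc1.[K+] | intermediate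
9 | (E)-N-methoxy-N-methylicos-15-enamide | CCCC/C=C/CCCCCCCCCCCCCC(=O)N(C)OC | intermediate
10 | 3-methylpentane-2,4-dione | CC(=O)C(C)C(C)=O | starting material
11 | dimethyl carbonate | COC(=O)OC | starting material
12 | dilithium 3-methylpenta-1,3-diene-2,4-diolate, the dianion of 10 (not isolated) | [Li+].[Li+].C=C([O-])C(C)=C(C)[O-] | intermediate
13 | methyl 4-methyl-3,5-dioxohexanoate | CC(=O)C(C)C(=O)CC(=O)OC | intermediate
14 | trilithium trianion of 13, drawn as the tris-enolate (not isolated) | [Li+].[Li+].[Li+].C=C([O-])C(C)=C([O-])C=C([O-])OC | intermediate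
15 | methyl (E)-4-methyl-3,5,7-trioxohexacos-21-enoate | CCCC/C=C/CCCCCCCCCCCCCC(=O)CC(=O)C(C)C(=O)CC(=O)OC | intermediate
16 | methyl 2-hydroxy-5-methyl-4,6-dioxo-2-[(E)-nonadec-14-enyl]cyclohexane-1-carboxylate, mixture of diastereomers (not isolated) | CCCC/C=C/CCCCCCCCCCCCCC1(O)CC(=O)C(C)C(=O)C1C(=O)OC | intermediate
17 | methyl 2,4-dihydroxy-3-methyl-6-[(E)-nonadec-14-enyl]benzoate | CCCC/C=C/CCCCCCCCCCCCCc1cc(O)c(C)c(O)c1C(=O)OC | intermediate
18 | 2,4-dihydroxy-3-methyl-6-[(E)-nonadec-14-enyl]benzoic acid (not isolated) | CCCC/C=C/CCCCCCCCCCCCCc1cc(O)c(C)c(O)c1C(=O)O | intermediate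
19 | 2-methyl-5-[(E)-nonadec-14-enyl]benzene-1,3-diol | CCCC/C=C/CCCCCCCCCCCCCc1cc(O)c(C)c(O)c1 | intermediate
20 | 3-hydroxy-2-methyl-5-[(E)-nonadec-14-enyl]cyclohexa-2,5-diene-1,4-dione | CCCC/C=C/CCCCCCCCCCCCCC1=CC(=O)C(C)=C(O)C1=O | intermediate
21 | 5-(benzylamino)-3-methyl-6-[(E)-nonadec-14-enyl]benzene-1,2,4-triol (not isolated) | CCCC/C=C/CCCCCCCCCCCCCc1c(NCc2ccccc2)c(O)c(C)c(O)c1O | intermediate
22 | 2-(benzylamino)-5-hydroxy-6-methyl-3-[(E)-nonadec-14-enyl]cyclohexa-2,5-diene-1,4-dione | CCCC/C=C/CCCCCCCCCCCCCC1=C(NCc2ccccc2)C(=O)C(C)=C(O)C1=O | intermediate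
23 | 2,5-dihydroxy-3-methyl-6-[(E)-nonadec-14-enyl]cyclohexa-2,5-diene-1,4-dione | CCCC/C=C/CCCCCCCCCCCCCC1=C(O)C(=O)C(C)=C(O)C1=O | target

**Summary**
Total step count: 12.
Longest linear sequence: 9 steps (steps 3, 4, 5, 7, 8, 9, 10, 11 and 12, from ω-pentadecalactone).

**Steps most likely to fail**

Step 7. What may go wrong: incomplete generation of the trianion, or proton transfer from the α-methylene of the amide, so that the terminal carbanion is quenched and not acylated; premature cyclisation of the polyketone during acidic work-up. Fallback: the order of the two chain-building acylations is reversed. It sets out from amide 9 and dianion 12 (made from diketone 10 as in step 6). Acylation of 12 with 9 should give (E)-3-methylpentacos-20-ene-2,4,6-trione F1. LiN(iPr)2 (3 equiv) in THF should convert this into its trilithium trianion F2, deprotonated at the terminal methyl in preference to the chain methylene, and CO2 should carboxylate that carbon to give (E)-4-methyl-3,5,7-trioxohexacos-21-enoic acid F3. Immediate methylation of the acid with Me3SiCHN2 in toluene/MeOH at 0 °C should give 15, where the route is rejoined before the key step.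

Step 8. What may go wrong: ring closure in the wrong mode (Claisen attack of C6 on the ester, O-cyclisation to a pyranone) or retro-Claisen cleavage of the 2-methyl-1,3-diketone unit by methoxide. Fallback: the same C2-to-C7 aldol is run on a carboxylate released from a pyranone, so that no ester is present for a Claisen closure. It sets out from diketo ester 13 and amide 9. Lactonisation of 13 (DBU, toluene, reflux) should give 4-hydroxy-5,6-dimethyl-2H-pyran-2-one F4. LiN(iPr)2 (2 equiv) should form its dilithium dianion F5 at the hydroxyl and the C6 methyl, and acylation by 9 should give 4-hydroxy-5-methyl-6-[(E)-2-oxohenicos-16-enyl]-2H-pyran-2-one F6. Warm aq. KOH/MeOH should open the lactone to the triketo carboxylate (the salt of acid F3 of the first fallback), which can only close by the aldol and should give, after acidification, acid 18. The route is rejoined at 18, at the decarboxylation stage of step 9.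

Step 11. What may go wrong: sluggish conjugate addition at the ring carbon next to the C19 chain because the amine first deprotonates the hydroxyquinone, with slow decomposition of the quinone competing. Fallback: the last oxygen is brought in by Thiele–Winter acetoxylation. It sets out from 20. Ac2O with BF3·OEt2 at 0 °C → rt (kept cold and short to spare the chain alkene) should give 3-methyl-6-[(E)-nonadec-14-enyl]benzene-1,2,4,5-tetrayl tetraacetate F7. Methanolysis with K2CO3 in MeOH open to air should release 3-methyl-6-[(E)-nonadec-14-enyl]benzene-1,2,4,5-tetraol F8, which is not isolated and should autoxidise to the dihydroxyquinone. The route is rejoined at the target 23, replacing steps 11 and 12.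

**Further compounds**
F1 | step 7 | (E)-3-methylpentacos-20-ene-2,4,6-trione | CCCC/C=C/CCCCCCCCCCCCCC(=O)CC(=O)C(C)C(C)=O
F2 | step 7 | trilithium trianion of F1, drawn as the tris-enolate | [Li+].[Li+].[Li+].C=C([O-])C(C)=C([O-])C=C([O-])CCCCCCCCCCCCC/C=C/CCCC
F3 | step 7 | (E)-4-methyl-3,5,7-trioxohexacos-21-enoic acid | CCCC/C=C/CCCCCCCCCCCCCC(=O)CC(=O)C(C)C(=O)CC(=O)O
F4 | step 8 | 4-hydroxy-5,6-dimethyl-2H-pyran-2-one | CC1=C(C)C(O)=CC(=O)O1
F5 | step 8 | dilithium dianion of F4 | [Li+].[Li+].[CH2-]C1=C(C)C([O-])=CC(=O)O1
F6 | step 8 | 4-hydroxy-5-methyl-6-[(E)-2-oxohenicos-16-enyl]-2H-pyran-2-one | CCCC/C=C/CCCCCCCCCCCCCC(=O)CC1=C(C)C(O)=CC(=O)O1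
F7 | step 11 | 3-methyl-6-[(E)-nonadec-14-enyl]benzene-1,2,4,5-tetrayl tetraacetate | CCCC/C=C/CCCCCCCCCCCCCc1c(OC(C)=O)c(OC(C)=O)c(C)c(OC(C)=O)c1OC(C)=O
F8 | step 11 | 3-methyl-6-[(E)-nonadec-14-enyl]benzene-1,2,4,5-tetraol | CCCC/C=C/CCCCCCCCCCCCCc1c(O)c(O)c(C)c(O)c1O
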